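Everything rests on opening ring A into an acyclic α′-diazo enone and methoxyacetylene. Ring A has oxygen on carbon 1 (OMe) and carbon 3 (OH) flanking the lone hydrogen on carbon 2, and three adjacent carbon substituents on carbons 4, 5 and 6; this maps onto a fully substituted vinylketene joined to an ynol ether. In one irradiation-then-warming operation the diazo ketone rearranges, takes up the alkyne and aromatizes, so that the pentasubstituted ring A appears with its two oxygens already differentiated. The precursor is an (E)-enone that carries both 4-benzyloxybenzyl groups, the complete ring B on its two-carbon bridge, and a diazo group on the other α-carbon. Hydrogenolysis then frees the four phenols.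

Key step: step 11

Remarks on the chemistry:
- The target is achiral, so no stereocenter has to be set.
- Ring A is numbered so that carbon 1 bears OMe, carbon 2 the hydrogen, carbon 3 the hydroxyl, carbon 4 a 4-hydroxybenzyl group, carbon 5 the two-carbon bridge and carbon 6 the second 4-hydroxybenzyl group.
- Ring B is built from 2-bromo-4-hydroxybenzaldehyde so that the bromine marks the bridge carbon and the aldehyde carbon becomes the benzylic methylene.
- Methoxyacetylene, which is volatile and seldom stocked, is made fresh.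
- Counted from the diazo ketone, the key step makes four ring bonds, because the Wolff shift itself joins carbon 5 to carbon 6 of ring A.

Abbreviations: Bn = benzyl; ArB = 5-(benzyloxy)-2-[4-(benzyloxy)benzyl]phenyl, the protected ring B with its benzyl arm.

Step 1
Reactants: 1 2-bromo-4-hydroxybenzaldehyde
Product: 2 4-(benzyloxy)-2-bromobenzaldehyde
Conditions: BnBr (1.1 equiv), K2CO3, DMF, rt
Reagents that add atoms: benzyl bromide, BrCc1ccccc1
Why: Williamson ether synthesis: the phenoxide formed by K2CO3 is the only nucleophile and displaces bromide from benzyl bromide, while the aldehyde and the aryl bromide are inert under these conditions.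

Step 2
Reactants: 2 4-(benzyloxy)-2-bromobenzaldehyde; 3 4-(benzyloxy)phenylmagnesium bromide (commercial THF solution)
Product: 4 (±)-[4-(benzyloxy)-2-bromophenyl][4-(benzyloxy)phenyl]methanol
Conditions: 3 (1.2 equiv), THF, 0 °C; aq NH4Cl
Reagents that add atoms: none
Why: Grignard addition to the aldehyde is fast at 0 °C whereas bromine–magnesium exchange at the ortho bromide is not expected, and the carbinol center forms as a racemate that is removed in step 3.

Step 3
Reactants: 4 (±)-[4-(benzyloxy)-2-bromophenyl][4-(benzyloxy)phenyl]methanol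
Product: 5 4-(benzyloxy)-1-[4-(benzyloxy)benzyl]-2-bromobenzene (ArB–Br)
Conditions: Et3SiH (2.5 equiv), CF3CO2H (5 equiv), CH2Cl2, 0 °C
Reagents that add atoms: none
Why: Ionic hydrogenation: acid ionizes the carbinol to a benzhydryl cation stabilized by two para alkoxy groups, which takes hydride from the silane faster than it can alkylate an arene, and aryl benzyl ethers and the aryl bromide should tolerate brief exposure to CF3CO2H at 0 °C.

Step 4
Reactants: 5 4-(benzyloxy)-1-[4-(benzyloxy)benzyl]-2-bromobenzene; 6 diethyl allylphosphonate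
Product: 8 diethyl [3-(ArB)propyl]phosphonate, via alkylborane 7 (not isolated)
Conditions: 6 (1.4 equiv), 9-BBN (0.5 M in THF, 1.4 equiv), 0 °C to rt; then 5, PdCl2(dppf)·CH2Cl2 (5 mol %), 3 M aq K3PO4, DMF, 60 °C
Reagents that add atoms: none
Why: Anti-Markovnikov hydroboration of the terminal alkene followed by B-alkyl Suzuki–Miyaura coupling: the primary alkylborane transmetalates readily after oxidative addition of the aryl bromide to zerovalent palladium, the bidentate dppf ligand suppresses β-hydride elimination, and the phosphonate and benzyl ethers are spectators.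

Step 5
Reactants: 9 3-(4-hydroxyphenyl)propanoic acid
Product: 10 benzyl 3-[4-(benzyloxy)phenyl]propanoate
Conditions: BnBr (2.3 equiv), K2CO3, DMF, 60 °C
Reagents that add atoms: benzyl bromide (two equivalents), BrCc1ccccc1
Why: Double O-alkylation (Williamson ether synthesis at the phenol and carboxylate alkylation) gives the protected ester in one operation, and the benzyl ester serves directly as the acyl donor of step 6.

Step 6
Reactants: 8 diethyl [3-(ArB)propyl]phosphonate; 10 benzyl 3-[4-(benzyloxy)phenyl]propanoate
Product: 11 (±)-diethyl {1-[4-(benzyloxy)phenyl]-6-(ArB)-3-oxohexan-4-yl}phosphonate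
Conditions: 8 (1.0 equiv), 10 (1.1 equiv), THF, 0 °C; LiN(iPr)2 (commercial solution, 2.2 equiv) added dropwise; aq NH4Cl
Reagents that add atoms: none
Why: Claisen-type acylation of the α-lithiated phosphonate by the ester: the anion is generated in the presence of the ester, and the second equivalent of amide base converts the β-ketophosphonate into its stabilized enolate, which drives the condensation and prevents a second addition; the new stereocenter is racemic and disappears in step 8.

Step 7
Reactants: 12 2-[4-(benzyloxy)phenyl]ethanol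
Product: 13 [4-(benzyloxy)phenyl]acetaldehyde
Conditions: Dess–Martin periodinane (1.2 equiv), CH2Cl2, 0 °C to rt; used at once
Reagents that add atoms: none
Why: Dess–Martin oxidation stops cleanly at the aldehyde under neutral, non-aqueous conditions, which matters because the arylacetaldehyde enolizes and self-condenses easily and is therefore used without storage.

Step 8
Reactants: 11 (±)-diethyl {1-[4-(benzyloxy)phenyl]-6-(ArB)-3-oxohexan-4-yl}phosphonate; 13 [4-(benzyloxy)phenyl]acetaldehyde
Product: 14 (E)-1,6-bis[4-(benzyloxy)phenyl]-4-[2-(ArB)ethyl]hex-4-en-3-one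
Conditions: activated Ba(OH)2 (0.8 equiv), THF, rt; then 13 (1.5 equiv), THF/H2O (40:1), 0 °C to rt
Reagents that add atoms: none
Why: Horner–Wadsworth–Emmons olefination under mild heterogeneous Ba(OH)2 conditions: the stabilized phosphonate anion adds to the unhindered aldehyde, and reversible addition before elimination should place the aldehyde-derived substituent trans to the acyl group, giving the (E)-trisubstituted enone, whose geometry is in any case erased in step 11.

Step 9
Reactants: 14 (E)-1,6-bis[4-(benzyloxy)phenyl]-4-[2-(ArB)ethyl]hex-4-en-3-one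
Product: 17 (E)-1,6-bis[4-(benzyloxy)phenyl]-2-diazo-4-[2-(ArB)ethyl]hex-4-en-3-one, via lithium enolate 15 (not isolated), via trifluoroacetyl diketone 16 (not isolated)
Conditions: LiN(SiMe3)2 (1.0 M in THF, 1.1 equiv), THF, −78 °C; CF3CO2CH2CF3 (1.2 equiv), −78 °C; 5% aq HCl quench, crude carried on without purification; then 4-acetamidobenzenesulfonyl azide (1.5 equiv), Et3N (1.5 equiv), H2O (1 equiv), MeCN, rt
Reagents that add atoms: 4-acetamidobenzenesulfonyl azide, CC(=O)Nc1ccc(cc1)S(=O)(=O)N=[N+]=[N-]
Why: Detrifluoroacetylative (Regitz-type) diazo transfer: the hindered amide base at −78 °C should remove a proton from the accessible α′-methylene (the γ-methylene lies trans to the carbonyl and is not reached through the lithium-bound transition state), Claisen-type trifluoroacetylation activates that carbon, and the sulfonyl azide then delivers the diazo nitrogens while the trifluoroacetyl group leaves as the sulfonamide.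

Step 10
Reactants: 18 2-chloro-1,1-dimethoxyethane
Product: 20 methoxyacetylene, via sodium methoxyacetylide 19 (not isolated)
Conditions: NaNH2 (3.1 equiv), liquid NH3, −33 °C; NH3 evaporated; cold saturated aq NaCl, −20 °C; distilled (bp about 23 °C) into cold ClCH2CH2Cl
Reagents that add atoms: none
Why: Base-induced elimination sequence: NaNH2 removes methanol and then hydrogen chloride from the chloroacetal and deprotonates the resulting ynol ether, so that the stable sodium acetylide accumulates and the volatile alkyne is released only on cold aqueous quench.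

Step 11
Reactants: 17 (E)-1,6-bis[4-(benzyloxy)phenyl]-2-diazo-4-[2-(ArB)ethyl]hex-4-en-3-one; 20 methoxyacetylene
Product: 25 2,4-bis[4-(benzyloxy)benzyl]-5-methoxy-3-[2-(ArB)ethyl]phenol, via vinylketene 21 (not isolated), via vinylcyclobutenone 22 (not isolated), via dienylketene 23 (not isolated), via cyclohexadienone 24 (not isolated)
Conditions: 20 (5 equiv), degassed ClCH2CH2Cl (0.05 M), sealed Pyrex tube, hν 350–365 nm, rt; then 80 °C
Reagents that add atoms: none
Why: Danheiser benzannulation in its diazo ketone form: light beyond 320 nm, where the diazo enone absorbs and the benzyloxyarenes do not, expels N2 and the alkenyl group shifts from the carbonyl carbon to the diazo carbon (photochemical Wolff rearrangement, joining carbon 5 to carbon 6 of ring A) to give vinylketene 21. The unsubstituted, nucleophilic carbon of 20 attacks the ketene carbonyl carbon and the four-membered ring closes onto the ketene α-carbon ([2+2] addition, forming the bonds from carbon 2 to carbon 3 and from carbon 1 to carbon 6 of ring A) to give cyclobutenone 22. Warming reopens 22 by conrotatory 4π electrocyclic cleavage of the bond between carbons 3 and 6 to dienylketene 23, and ring A then closes by thermal disrotatory 6π electrocyclization between the ketene carbon and the alkene terminus (carbon 3 to carbon 4) to dienone 24, which tautomerizes to phenol 25. Counted from 17, four ring bonds are made and two (carbon 3 to carbon 5 and carbon 3 to carbon 6) are given up, and the closest known reaction type is this annulation of α′-diazo enones with alkoxy- and siloxyalkynes. No stereocenter survives: the quaternary carbon of 22 and the sp3 carbon of 24 are transient, the alkene geometry of 17 is erased, and reversible ring opening lets either geometric isomer of 23 funnel into the one that can close. The step needs regioselectivity in the cycloaddition, which the polarization of the ynol ether secures (OMe ends on carbon 1, next to carbon 6 and meta to the hydroxyl on carbon 3), and Wolff shift in preference to hydrogen migration from the benzylic methylene, which direct irradiation favours.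

Step 12
Reactants: 25 2,4-bis[4-(benzyloxy)benzyl]-5-methoxy-3-[2-(ArB)ethyl]phenol
Product: 26 2,4-bis(4-hydroxybenzyl)-3-{2-[5-hydroxy-2-(4-hydroxybenzyl)phenyl]ethyl}-5-methoxyphenol (target)
Conditions: H2 (1 atm), 10% Pd/C, EtOAc/MeOH (1:1), rt
Reagents that add atoms: none
Why: Catalytic hydrogenolysis cleaves the four benzylic C–O bonds of the aryl benzyl ethers, while the diarylmethane C–C bonds, the methyl ether and the arenes are not reduced at 1 atm and rt.

Compound list

1 | 2-bromo-4-hydroxybenzaldehyde | O=Cc1ccc(O)cc1Br | starting material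
2 | 4-(benzyloxy)-2-bromobenzaldehyde | O=Cc1ccc(OCc2ccccc2)cc1Br | intermediate
3 | 4-(benzyloxy)phenylmagnesium bromide | Br[Mg]c1ccc(OCc2ccccc2)cc1 | starting material
4 | (±)-[4-(benzyloxy)-2-bromophenyl][4-(benzyloxy)phenyl]methanol | OC(c1ccc(OCc2ccccc2)cc1)c1ccc(OCc2ccccc2)cc1Br | intermediate
5 | 4-(benzyloxy)-1-[4-(benzyloxy)benzyl]-2-bromobenzene | Brc1cc(OCc2ccccc2)ccc1Cc1ccc(OCc2ccccc2)cc1 | intermediate
6 | diethyl allylphosphonate | C=CCP(=O)(OCC)OCC | starting material
7 | diethyl [3-(9-borabicyclo[3.3.1]nonan-9-yl)propyl]phosphonate | CCOP(=O)(OCC)CCCB1C2CCCC1CCC2 | intermediate (not isolated)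
8 | diethyl (3-{5-(benzyloxy)-2-[4-(benzyloxy)benzyl]phenyl}propyl)phosphonate | CCOP(=O)(OCC)CCCc1cc(OCc2ccccc2)ccc1Cc1ccc(OCc2ccccc2)cc1 | intermediate
9 | 3-(4-hydroxyphenyl)propanoic acid | OC(=O)CCc1ccc(O)cc1 | starting material
10 | benzyl 3-[4-(benzyloxy)phenyl]propanoate | O=C(CCc1ccc(OCc2ccccc2)cc1)OCc1ccccc1 | intermediate
11 | (±)-diethyl {1-[4-(benzyloxy)phenyl]-6-(ArB)-3-oxohexan-4-yl}phosphonate | CCOP(=O)(OCC)C(CCc1cc(OCc2ccccc2)ccc1Cc1ccc(OCc2ccccc2)cc1)C(=O)CCc1ccc(OCc2ccccc2)cc1 | intermediate
12 | 2-[4-(benzyloxy)phenyl]ethanol | OCCc1ccc(OCc2ccccc2)cc1 | starting material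
13 | [4-(benzyloxy)phenyl]acetaldehyde | O=CCc1ccc(OCc2ccccc2)cc1 | intermediate
14 | (E)-1,6-bis[4-(benzyloxy)phenyl]-4-[2-(ArB)ethyl]hex-4-en-3-one | O=C(CCc1ccc(OCc2ccccc2)cc1)/C(CCc1cc(OCc2ccccc2)ccc1Cc1ccc(OCc2ccccc2)cc1)=C/Cc1ccc(OCc2ccccc2)cc1 | intermediate
15 | lithium (4E)-1,6-bis[4-(benzyloxy)phenyl]-4-[2-(ArB)ethyl]hexa-2,4-dien-3-olate (cross-conjugated α′-enolate, enolate geometry not defined) | [Li+].[O-]C(=CCc1ccc(OCc2ccccc2)cc1)/C(CCc1cc(OCc2ccccc2)ccc1Cc1ccc(OCc2ccccc2)cc1)=C/Cc1ccc(OCc2ccccc2)cc1 | intermediate (not isolated)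
16 | (±)-(E)-1,6-bis[4-(benzyloxy)phenyl]-4-[2-(ArB)ethyl]-2-(trifluoroacetyl)hex-4-en-3-one | O=C(C(Cc1ccc(OCc2ccccc2)cc1)C(=O)C(F)(F)F)/C(CCc1cc(OCc2ccccc2)ccc1Cc1ccc(OCc2ccccc2)cc1)=C/Cc1ccc(OCc2ccccc2)cc1 | intermediate (not isolated)
17 | (E)-1,6-bis[4-(benzyloxy)phenyl]-2-diazo-4-[2-(ArB)ethyl]hex-4-en-3-one | [N-]=[N+]=C(Cc1ccc(OCc2ccccc2)cc1)C(=O)/C(CCc1cc(OCc2ccccc2)ccc1Cc1ccc(OCc2ccccc2)cc1)=C/Cc1ccc(OCc2ccccc2)cc1 | intermediate
18 | 2-chloro-1,1-dimethoxyethane | COC(CCl)OC | starting material
19 | sodium methoxyacetylide | [Na+].[C-]#COC | intermediate (not isolated)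
20 | methoxyacetylene | COC#C | intermediate
21 | (E)-2-[4-(benzyloxy)benzyl]-5-[4-(benzyloxy)phenyl]-3-[2-(ArB)ethyl]penta-1,3-dien-1-one (vinylketene) | O=C=C(Cc1ccc(OCc2ccccc2)cc1)/C(CCc1cc(OCc2ccccc2)ccc1Cc1ccc(OCc2ccccc2)cc1)=C/Cc1ccc(OCc2ccccc2)cc1 | intermediate (not isolated)
22 | (±)-4-[4-(benzyloxy)benzyl]-3-methoxy-4-[(E)-1-[4-(benzyloxy)phenyl]-5-(ArB)pent-2-en-3-yl]cyclobut-2-en-1-one | COC3=CC(=O)C3(Cc1ccc(OCc2ccccc2)cc1)/C(CCc1cc(OCc2ccccc2)ccc1Cc1ccc(OCc2ccccc2)cc1)=C/Cc1ccc(OCc2ccccc2)cc1 | intermediate (not isolated)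
23 | 4-[4-(benzyloxy)benzyl]-7-[4-(benzyloxy)phenyl]-3-methoxy-5-[2-(ArB)ethyl]hepta-1,3,5-trien-1-one (dienylketene; ketene unit and alkenyl group cis across the 3,4-double bond, 5,6-double bond E) | O=C=C/C(OC)=C(Cc1ccc(OCc2ccccc2)cc1)\C(CCc1cc(OCc2ccccc2)ccc1Cc1ccc(OCc2ccccc2)cc1)=C\Cc1ccc(OCc2ccccc2)cc1 | intermediate (not isolated)
24 | (±)-4,6-bis[4-(benzyloxy)benzyl]-3-methoxy-5-[2-(ArB)ethyl]cyclohexa-2,4-dien-1-one | COC1=CC(=O)C(Cc2ccc(OCc3ccccc3)cc2)C(CCc2cc(OCc3ccccc3)ccc2Cc2ccc(OCc3ccccc3)cc2)=C1Cc4ccc(OCc5ccccc5)cc4 | intermediate (not isolated)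
25 | 2,4-bis[4-(benzyloxy)benzyl]-5-methoxy-3-[2-(ArB)ethyl]phenol | COc1cc(O)c(Cc2ccc(OCc3ccccc3)cc2)c(CCc2cc(OCc3ccccc3)ccc2Cc2ccc(OCc3ccccc3)cc2)c1Cc1ccc(OCc2ccccc2)cc1 | intermediate
26 | 2,4-bis(4-hydroxybenzyl)-3-{2-[5-hydroxy-2-(4-hydroxybenzyl)phenyl]ethyl}-5-methoxyphenol | COc1cc(O)c(Cc2ccc(O)cc2)c(CCc2cc(O)ccc2Cc2ccc(O)cc2)c1Cc1ccc(O)cc1 | target

Total step count: 12. Longest linear sequence: 9 steps (steps 1, 2, 3, 4, 6, 8, 9, 11, 12).

Steps most likely to fail

Step 11. The short-lived vinylketene may be captured too slowly by the volatile ynol ether, which can be lost by evaporation or polymerization. The ketene would then be diverted into dimers or into O-acylation of the product phenol. The fallback changes the two-carbon partner and makes the annulation stepwise; it sets out from 17 and rejoins the route at 22 and hence 25. Diazo ketone 17 would be irradiated as in step 11 in the presence of commercial 1,1-dimethoxyethene, whose much more nucleophilic double bond should intercept ketene 21 in a polar [2+2] addition. This should give (±)-2-[4-(benzyloxy)benzyl]-3,3-dimethoxy-2-[(E)-1-[4-(benzyloxy)phenyl]-5-(ArB)pent-2-en-3-yl]cyclobutan-1-one F1. Loss of methanol from F1 on silica gel or on brief warming should give cyclobutenone 22, and heating in toluene at 80–110 °C should carry 22 through 23 and 24 to 25.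

Step 9. A proton may be transferred from the γ-methylene, which is both benzylic and vinylogous, during enolate formation or during the slower acylation. The extended dienolate would then lead to acylation at the wrong carbon or to migration of the double bond out of conjugation with the ketone. The fallback installs the diazo group before the alkene exists; it sets out from 11 and returns at 17. Ketophosphonate 11 would be converted into its α,γ-dianion (NaH, then n-BuLi, THF, 0 to −78 °C), in which the second deprotonation can only occur at the methylene on the far side of the ketone. Acylation of this more reactive terminus with CF3CO2CH2CF3 should give diethyl {1-[4-(benzyloxy)phenyl]-6-(ArB)-3-oxo-2-(trifluoroacetyl)hexan-4-yl}phosphonate F2. Deacylative diazo transfer (4-acetamidobenzenesulfonyl azide, Et3N, MeCN, rt) should give diethyl {1-[4-(benzyloxy)phenyl]-2-diazo-6-(ArB)-3-oxohexan-4-yl}phosphonate F3. Horner–Wadsworth–Emmons olefination of F3 with aldehyde 13 under the Ba(OH)2 conditions of step 8 should then give 17 directly.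

Step 8. Base-induced self-condensation of the enolizable arylacetaldehyde may outrun the slow olefination by the hindered α-branched phosphonate anion, and the new double bond may migrate into conjugation with the arene. The fallback builds the alkene under neutral conditions; it sets out from 11 and returns at 14. Olefination of 11 with aqueous formaldehyde (K2CO3, THF/H2O, rt), which cannot enolize, should give 1-[4-(benzyloxy)phenyl]-4-methylidene-6-(ArB)hexan-3-one F4. Its partner, 1-allyl-4-(benzyloxy)benzene F5, would be made from 4-allylphenol with BnBr and K2CO3 in DMF. Cross-metathesis of F4 with F5 (3 equiv) using second-generation Grubbs catalyst RuCl2(=CHPh)(H2IMes)(PCy3) in CH2Cl2 at 40 °C should give 14 as the (E)-isomer.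

Further compounds

F1 | step 11 | (±)-2-[4-(benzyloxy)benzyl]-3,3-dimethoxy-2-[(E)-1-[4-(benzyloxy)phenyl]-5-(ArB)pent-2-en-3-yl]cyclobutan-1-one | COC3(OC)CC(=O)C3(Cc1ccc(OCc2ccccc2)cc1)/C(CCc1cc(OCc2ccccc2)ccc1Cc1ccc(OCc2ccccc2)cc1)=C/Cc1ccc(OCc2ccccc2)cc1
F2 | step 9 | diethyl {1-[4-(benzyloxy)phenyl]-6-(ArB)-3-oxo-2-(trifluoroacetyl)hexan-4-yl}phosphonate | CCOP(=O)(OCC)C(CCc1cc(OCc2ccccc2)ccc1Cc1ccc(OCc2ccccc2)cc1)C(=O)C(Cc1ccc(OCc2ccccc2)cc1)C(=O)C(F)(F)F
F3 | step 9 | diethyl {1-[4-(benzyloxy)phenyl]-2-diazo-6-(ArB)-3-oxohexan-4-yl}phosphonate | CCOP(=O)(OCC)C(CCc1cc(OCc2ccccc2)ccc1Cc1ccc(OCc2ccccc2)cc1)C(=O)C(=[N+]=[N-])Cc1ccc(OCc2ccccc2)cc1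
F4 | step 8 | 1-[4-(benzyloxy)phenyl]-4-methylidene-6-(ArB)hexan-3-one | C=C(CCc1cc(OCc2ccccc2)ccc1Cc1ccc(OCc2ccccc2)cc1)C(=O)CCc1ccc(OCc2ccccc2)cc1
F5 | step 8 | 1-allyl-4-(benzyloxy)benzene | C=CCc1ccc(OCc2ccccc2)cc1
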